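## Retrosynthetic overview

1. The strategy rests on the six-membered ring of 18 (C1 ketone, C2=C3, C4H2, C5 carbinol, C6H2). Its enone C1(=O)–C2=C3 with unsubstituted C2 comes from 3-chloro ketone 16, and 16 comes from oxidative scission of the shared C1–C3 bond of 1-siloxybicyclo[3.1.0]hexane 15, whose cyclopropane CH2 is C2.
2. 15 ⇐ cyclopropanol 14 ⇐ intramolecular Kulinkovich cyclopropanation of hex-5-enoate 13 (ester carbon = C1, its CH2 = C6, carbinol = C5, allyl = C4–C3=C2). The five-membered ring and the cyclopropane close together first; the six-membered ring appears only when the five-membered ring is enlarged in the key step.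
3. 13 ⇐ ketone 12 ⇐ Fukuyama coupling of thioester 7 with the C17 alkylzinc 11, made from linoleic acid 8 by decarboxylative iodination.
4. 7 ⇐ (S)-half-ester 5 ⇐ enzymatic desymmetrisation of prochiral diester 4 (sets C5, the only stereocentre of 18) ⇐ Barbier allylation of keto diester 1 with allyl bromide 2.
5. Endgame: dehydrochlorination to the C2=C3 enone, then acid removal of the dioxolane and the triethylsilyl ether.

Key step: step 10

Assumption: pig liver esterase is taken to select between the enantiotopic ester arms of 4 in the sense known for the 3-hydroxy-3-methyl congener, which leads to the (S)-half-ester 5; compounds 14–16 are carried as diastereomer mixtures and one isomer of each is drawn.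

## Route

Step 1
Reactants: 1 dimethyl 3-oxopentanedioate; 2 allyl bromide
Product: 4 dimethyl 3-hydroxy-3-(prop-2-en-1-yl)pentanedioate, via allylzinc bromide 3 (not isolated)
Conditions: Zn dust, THF/sat. aq. NH4Cl, 0 °C → rt
Reagents that add atoms: zinc, [Zn] (kept only in intermediate 3)
Why: Barbier allylation, in which zinc inserts into the allylic C–Br bond and the allylzinc adds to the ketone in a buffered aqueous medium that leaves the acidic keto diester undeprotonated; C3 carries two identical CH2CO2Me arms, so no stereocentre is formed.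

Step 2
Reactants: 4 dimethyl 3-hydroxy-3-(prop-2-en-1-yl)pentanedioate
Product: 5 (3S)-3-hydroxy-5-methoxy-5-oxo-3-(prop-2-en-1-yl)pentanoic acid
Conditions: pig liver esterase, 0.1 M phosphate buffer pH 7.5, rt, pH-stat (1 M NaOH); then aq. HCl to pH 2
Reagents that add atoms: water, O
Why: Enzymatic desymmetrisation of a prochiral diester, in which the esterase hydrolyses one of the two enantiotopic CH2CO2Me arms and so sets the only permanent stereocentre (C3 here, C5 of the target), the sense being assigned by analogy with the 3-hydroxy-3-methyl congener.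

Step 3
Reactants: 5 (3S)-3-hydroxy-5-methoxy-5-oxo-3-(prop-2-en-1-yl)pentanoic acid
Product: 6 methyl (3R)-5-(ethylsulfanyl)-3-hydroxy-5-oxo-3-(prop-2-en-1-yl)pentanoate
Conditions: EtSH, DCC, DMAP (cat.), CH2Cl2, 0 °C → rt
Reagents that add atoms: ethanethiol, CCS
Why: Steglich-type carbodiimide thioesterification of the free acid, in which the hindered tertiary alcohol is not acylated and the stereocentre is untouched (the descriptor changes only because the priorities change).

Step 4
Reactants: 6 methyl (3R)-5-(ethylsulfanyl)-3-hydroxy-5-oxo-3-(prop-2-en-1-yl)pentanoate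
Product: 7 methyl (3R)-5-(ethylsulfanyl)-5-oxo-3-(prop-2-en-1-yl)-3-[(triethylsilyl)oxy]pentanoate
Conditions: TESOTf, 2,6-lutidine, CH2Cl2, −78 → 0 °C
Reagents that add atoms: triethylsilyl trifluoromethanesulfonate, CC[Si](CC)(CC)OS(=O)(=O)C(F)(F)F
Why: O-Silylation with a silyl triflate and a hindered pyridine base, which caps even a tertiary alcohol and removes the protic site before the organozinc step while blocking retro-aldol and dehydration once the β-ketone is in place.

Step 5
Reactants: 8 linoleic acid
Product: 10 (6Z,9Z)-17-iodoheptadeca-6,9-diene, via Barton ester 9 (not isolated)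
Conditions: 1-hydroxypyridine-2(1H)-thione, DCC, DMAP (cat.), CH2Cl2, 0 °C → rt, dark; then CHI3, PhMe, tungsten lamp, rt
Reagents that add atoms: iodoform, IC(I)I; 1-hydroxypyridine-2(1H)-thione, On1ccccc1=S (kept only in intermediate 9)
Why: Barton decarboxylative iodination, in which the thiohydroxamate ester fragments under visible light to the primary C17 radical and this takes iodine from iodoform in a chain process; the radical sits seven carbons from the nearest alkene and has no low-strain cyclisation open to it, so the Z,Z-skipped diene should be carried through.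

Step 6
Reactants: 7 methyl (3R)-5-(ethylsulfanyl)-5-oxo-3-(prop-2-en-1-yl)-3-[(triethylsilyl)oxy]pentanoate; 10 (6Z,9Z)-17-iodoheptadeca-6,9-diene
Product: 12 methyl (3S,13Z,16Z)-5-oxo-3-(prop-2-en-1-yl)-3-[(triethylsilyl)oxy]docosa-13,16-dienoate, via alkylzinc iodide 11 (not isolated)
Conditions: 10, Zn dust (activated with 1,2-dibromoethane and TMSCl), THF, 40 °C; then 7, PdCl2(PPh3)2 (5 mol%), PhMe, rt
Reagents that add atoms: zinc, [Zn] (kept only in intermediate 11)
Why: Fukuyama coupling, in which zerovalent palladium formed in situ inserts into the C–S bond, the alkylzinc iodide transmetallates and reductive elimination gives the ketone without over-addition, the methyl ester, silyl ether and alkenes being inert to the weakly nucleophilic organozinc.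

Step 7
Reactants: 12 methyl (3S,13Z,16Z)-5-oxo-3-(prop-2-en-1-yl)-3-[(triethylsilyl)oxy]docosa-13,16-dienoate
Product: 13 methyl (3S)-3-({2-[(8Z,11Z)-heptadeca-8,11-dien-1-yl]-1,3-dioxolan-2-yl}methyl)-3-[(triethylsilyl)oxy]hex-5-enoate
Conditions: TMSOCH2CH2OTMS, TMSOTf (5 mol%), CH2Cl2, −78 → −20 °C; pyridine quench
Reagents that add atoms: 1,2-bis(trimethylsilyloxy)ethane, C[Si](C)(C)OCCO[Si](C)(C)C
Why: Aprotic silyl-triflate-catalysed acetalisation (Noyori conditions), which converts the ketone into the dioxolane at low temperature without Brønsted acid or water, so the β-silyloxy ketone should not dehydrate; the mask is needed because the next step uses a Grignard reagent.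

Step 8
Reactants: 13 methyl (3S)-3-({2-[(8Z,11Z)-heptadeca-8,11-dien-1-yl]-1,3-dioxolan-2-yl}methyl)-3-[(triethylsilyl)oxy]hex-5-enoate
Product: 14 (1R,3R,5R)-3-({2-[(8Z,11Z)-heptadeca-8,11-dien-1-yl]-1,3-dioxolan-2-yl}methyl)-3-[(triethylsilyl)oxy]bicyclo[3.1.0]hexan-1-ol
Conditions: Ti(OiPr)4 (1.2 equiv), c-C5H9MgCl (4.5 equiv, added over 2 h), THF, rt
Reagents that add atoms: none
Why: Intramolecular Kulinkovich cyclopropanation by ligand exchange, in which the cyclopentene titanacyclopropane passes titanium to the terminal allyl alkene only (the 1,2-disubstituted Z-alkenes do not exchange) and the new titanacyclopropane adds to the tethered ester carbon, loses methoxide and forms C1–C2 and C1–C3; the cis ring fusion is enforced by the three-membered ring, while the relation of the new centres C1 and C3 to C5 is uncontrolled and need not be controlled because both are destroyed later.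

Step 9
Reactants: 14 (1R,3R,5R)-3-({2-[(8Z,11Z)-heptadeca-8,11-dien-1-yl]-1,3-dioxolan-2-yl}methyl)-3-[(triethylsilyl)oxy]bicyclo[3.1.0]hexan-1-ol
Product: 15 triethyl{[(1R,3R,5R)-3-({2-[(8Z,11Z)-heptadeca-8,11-dien-1-yl]-1,3-dioxolan-2-yl}methyl)-1-[(trimethylsilyl)oxy]bicyclo[3.1.0]hexan-3-yl]oxy}silane
Conditions: TMSOTf, Et3N, CH2Cl2, −78 → 0 °C
Reagents that add atoms: trimethylsilyl trifluoromethanesulfonate, C[Si](C)(C)OS(=O)(=O)C(F)(F)F
Why: O-Silylation of the tertiary cyclopropanol with a silyl triflate and excess amine base, which is fast at low temperature and avoids the acid- or base-induced opening of the free cyclopropanol to a 2-methylcyclopentanone.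

Step 10
Reactants: 15 triethyl{[(1R,3R,5R)-3-({2-[(8Z,11Z)-heptadeca-8,11-dien-1-yl]-1,3-dioxolan-2-yl}methyl)-1-[(trimethylsilyl)oxy]bicyclo[3.1.0]hexan-3-yl]oxy}silane
Product: 16 (3R,5R)-5-chloro-3-({2-[(8Z,11Z)-heptadeca-8,11-dien-1-yl]-1,3-dioxolan-2-yl}methyl)-3-[(triethylsilyl)oxy]cyclohexan-1-one
Conditions: FeCl3 (2.5 equiv), pyridine (1.0 equiv), DMF, 0 °C → rt
Reagents that add atoms: iron trichloride, Cl[Fe](Cl)Cl
Why: Oxidative ring expansion of a siloxycyclopropane by iron trichloride, a known reaction type for 1-siloxybicyclo[n.1.0]alkanes: trivalent iron takes one electron from the electron-rich O–C1 cyclopropane, the silyl group leaves as its chloride, and the C1 oxygen-centred radical equivalent undergoes β-scission of the shared C1–C3 bond to give the C1 ketone and a secondary C3 radical, which takes a chlorine atom from a second FeCl3 and leaves divalent iron. The six-membered ring C1–C6 is therefore made by fragmentation of the zero-atom bridge of the bicycle (enlargement of the five-membered ring by the cyclopropane methylene C2), not by a ring-closing bond, so no exo or endo closure mode is involved. The one new stereocentre, C3–Cl (C5 in the name of 16), is set by chlorine transfer to a planar radical without useful control, and both epimers, like both ring-fusion diastereomers of 15, converge in step 11. The selectivity that matters is which cyclopropane bond breaks: scission of C1–C3 gives a secondary ring radical and releases the strain of the ring fusion, whereas scission of C1–C2 would give a primary radical, so the ring-expanded 3-chloro ketone should dominate. Chemoselectivity rests on the siloxycyclopropane being by far the most oxidisable group: the isolated Z-alkenes are not oxidised by FeCl3, the C3 radical is remote from them and should be trapped by chlorine transfer faster than it can abstract a bis-allylic hydrogen, and DMF with pyridine tempers the Lewis acidity so that the dioxolane and the triethylsilyl ether should survive.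

Step 11
Reactants: 16 (3R,5R)-5-chloro-3-({2-[(8Z,11Z)-heptadeca-8,11-dien-1-yl]-1,3-dioxolan-2-yl}methyl)-3-[(triethylsilyl)oxy]cyclohexan-1-one
Product: 17 (5R)-5-({2-[(8Z,11Z)-heptadeca-8,11-dien-1-yl]-1,3-dioxolan-2-yl}methyl)-5-[(triethylsilyl)oxy]cyclohex-2-en-1-one
Conditions: NaOAc, MeOH, rt → 45 °C
Reagents that add atoms: none
Why: E1cB dehydrochlorination, in which acetate enolises the ketone toward C2 and chloride leaves from C3 to give the conjugated C2=C3 enone; chloride is a far better β-leaving group than the tertiary silyloxy group at C5, so elimination toward C5–C6 (the path to a phenol) should not compete under this weak base.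

Step 12
Reactants: 17 (5R)-5-({2-[(8Z,11Z)-heptadeca-8,11-dien-1-yl]-1,3-dioxolan-2-yl}methyl)-5-[(triethylsilyl)oxy]cyclohex-2-en-1-one
Product: 18 (5S)-5-hydroxy-5-[(10Z,13Z)-2-oxononadeca-10,13-dien-1-yl]cyclohex-2-en-1-one
Conditions: 1 M aq. HCl/THF (1:4), 0 °C → rt
Reagents that add atoms: water, O
Why: Acid-catalysed acetal hydrolysis together with protodesilylation of the triethylsilyl ether in dilute aqueous acid at or below room temperature, conditions under which a tertiary β-hydroxy ketone is not normally dehydrated; no bond to C5 is broken, so its configuration is retained (the descriptor changes only through the priorities).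

## Compound list

1 | dimethyl 3-oxopentanedioate | COC(=O)CC(=O)CC(=O)OC | starting material
2 | allyl bromide (3-bromoprop-1-ene) | C=CCBr | starting material
3 | allylzinc bromide | C=CC[Zn]Br | intermediate (not isolated)
4 | dimethyl 3-hydroxy-3-(prop-2-en-1-yl)pentanedioate | COC(=O)CC(O)(CC=C)CC(=O)OC | intermediate
5 | (3S)-3-hydroxy-5-methoxy-5-oxo-3-(prop-2-en-1-yl)pentanoic acid | OC(=O)C[C@@](CC(=O)OC)(O)CC=C | intermediate
6 | methyl (3R)-5-(ethylsulfanyl)-3-hydroxy-5-oxo-3-(prop-2-en-1-yl)pentanoate | CCSC(=O)C[C@@](CC(=O)OC)(O)CC=C | intermediate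
7 | methyl (3R)-5-(ethylsulfanyl)-5-oxo-3-(prop-2-en-1-yl)-3-[(triethylsilyl)oxy]pentanoate | CCSC(=O)C[C@@](CC(=O)OC)(O[Si](CC)(CC)CC)CC=C | intermediate
8 | linoleic acid, (9Z,12Z)-octadeca-9,12-dienoic acid | CCCCC/C=C\C/C=C\CCCCCCCC(=O)O | starting material
9 | Barton ester, 2-thioxopyridin-1(2H)-yl (9Z,12Z)-octadeca-9,12-dienoate | CCCCC/C=C\C/C=C\CCCCCCCC(=O)On1ccccc1=S | intermediate (not isolated)
10 | (6Z,9Z)-17-iodoheptadeca-6,9-diene, the (8Z,11Z)-heptadeca-8,11-dien-1-yl iodide | CCCCC/C=C\C/C=C\CCCCCCCI | intermediate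
11 | [(8Z,11Z)-heptadeca-8,11-dien-1-yl]zinc iodide | CCCCC/C=C\C/C=C\CCCCCCC[Zn]I | intermediate (not isolated)
12 | methyl (3S,13Z,16Z)-5-oxo-3-(prop-2-en-1-yl)-3-[(triethylsilyl)oxy]docosa-13,16-dienoate | CCCCC/C=C\C/C=C\CCCCCCCC(=O)C[C@@](CC(=O)OC)(O[Si](CC)(CC)CC)CC=C | intermediate
13 | methyl (3S)-3-({2-[(8Z,11Z)-heptadeca-8,11-dien-1-yl]-1,3-dioxolan-2-yl}methyl)-3-[(triethylsilyl)oxy]hex-5-enoate | CCCCC/C=C\C/C=C\CCCCCCCC1(OCCO1)C[C@@](CC(=O)OC)(O[Si](CC)(CC)CC)CC=C | intermediate
14 | (1R,3R,5R)-3-({2-[(8Z,11Z)-heptadeca-8,11-dien-1-yl]-1,3-dioxolan-2-yl}methyl)-3-[(triethylsilyl)oxy]bicyclo[3.1.0]hexan-1-ol; cis-fused, drawn with the C3 silyloxy group anti to the cyclopropane CH2, expected together with its (1S,3R,5S) diastereomer | CCCCC/C=C\C/C=C\CCCCCCCC1(OCCO1)C[C@@]2(O[Si](CC)(CC)CC)C[C@H]3C[C@@]3(O)C2 | intermediate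
15 | triethyl{[(1R,3R,5R)-3-({2-[(8Z,11Z)-heptadeca-8,11-dien-1-yl]-1,3-dioxolan-2-yl}methyl)-1-[(trimethylsilyl)oxy]bicyclo[3.1.0]hexan-3-yl]oxy}silane; same drawn diastereomer as 14 | CCCCC/C=C\C/C=C\CCCCCCCC1(OCCO1)C[C@@]2(O[Si](CC)(CC)CC)C[C@H]3C[C@@]3(O[Si](C)(C)C)C2 | intermediate
16 | (3R,5R)-5-chloro-3-({2-[(8Z,11Z)-heptadeca-8,11-dien-1-yl]-1,3-dioxolan-2-yl}methyl)-3-[(triethylsilyl)oxy]cyclohexan-1-one; drawn chloride epimer, the (3R,5S) epimer is expected as well | CCCCC/C=C\C/C=C\CCCCCCCC1(OCCO1)C[C@@]2(O[Si](CC)(CC)CC)C[C@@H](Cl)CC(=O)C2 | intermediate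
17 | (5R)-5-({2-[(8Z,11Z)-heptadeca-8,11-dien-1-yl]-1,3-dioxolan-2-yl}methyl)-5-[(triethylsilyl)oxy]cyclohex-2-en-1-one | CCCCC/C=C\C/C=C\CCCCCCCC1(OCCO1)C[C@@]2(O[Si](CC)(CC)CC)CC=CC(=O)C2 | intermediate
18 | (5S)-5-hydroxy-5-[(10Z,13Z)-2-oxononadeca-10,13-dien-1-yl]cyclohex-2-en-1-one (CNP0252404.1) | CCCCC/C=C\C/C=C\CCCCCCCC(=O)C[C@@]1(O)CC=CC(=O)C1 | target

## Step count and risks

Total step count: 12. Longest linear sequence: 11 steps (steps 1–4 and 6–12, from dimethyl 3-oxopentanedioate); step 5 is a one-step side branch from linoleic acid.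

Steps most likely to fail:

1. Step 10 (key step). The cyclopropane may open at the exocyclic C1–C2 bond or by an ionic, Lewis-acid pathway instead of the radical scission of C1–C3. The acetal and silyl ether may also be lost under FeCl3, followed by dehydration at C5 and aromatisation. The fallback builds the C2=C3 bond directly by ring-closing metathesis; it sets out from 13 and comes back to the route at 17. The methyl ester of 13 would be converted with MeNH(OMe)·HCl and i-PrMgCl (THF, −20 °C) into the Weinreb amide (3S)-3-({2-[(8Z,11Z)-heptadeca-8,11-dien-1-yl]-1,3-dioxolan-2-yl}methyl)-N-methoxy-N-methyl-3-[(triethylsilyl)oxy]hex-5-enamide F1. Vinylmagnesium bromide (THF, 0 °C) would then give the vinyl ketone (5R)-5-({2-[(8Z,11Z)-heptadeca-8,11-dien-1-yl]-1,3-dioxolan-2-yl}methyl)-5-[(triethylsilyl)oxy]octa-1,7-dien-3-one F2. Ring-closing metathesis of its vinyl ketone and allyl termini with the second-generation Grubbs catalyst (CH2Cl2, 40 °C, high dilution) would give enone 17. The two terminal alkenes engage the ruthenium carbene far faster than the internal Z-alkenes, and some exposure of the skipped diene to the catalyst is accepted in exchange.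

2. Step 2. The enzyme may discriminate the enantiotopic ester arms of the allyl-substituted diester poorly or in the reverse sense, giving half-ester of low enantiomeric purity or the wrong antipode. The fallback replaces the enzyme by alkaloid-mediated opening of a cyclic anhydride, where either antipode can be reached by the choice of pseudo-enantiomeric alkaloid; it sets out from 4 and comes back at 7. Silylation of 4 (TESOTf, 2,6-lutidine) would give dimethyl 3-(prop-2-en-1-yl)-3-[(triethylsilyl)oxy]pentanedioate F3. Saponification (LiOH, THF/MeOH/H2O, rt) would give 3-(prop-2-en-1-yl)-3-[(triethylsilyl)oxy]pentanedioic acid F4, and cyclodehydration (DCC, CH2Cl2) would give the anhydride 4-(prop-2-en-1-yl)-4-[(triethylsilyl)oxy]oxane-2,6-dione F5. Enantioselective methanolysis (MeOH, quinidine or quinine, whichever delivers the S series, toluene, −50 °C) would give the hemiester (3S)-5-methoxy-5-oxo-3-(prop-2-en-1-yl)-3-[(triethylsilyl)oxy]pentanoic acid F6. Thioesterification as in step 3 (EtSH, DCC, DMAP) would then give 7.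

3. Step 5. The radical chain may damage the skipped diene through iodine-atom or thiyl-mediated Z-to-E isomerisation or bis-allylic hydrogen abstraction, and the light-sensitive thiohydroxamate ester may decompose before it is intercepted by iodoform. The fallback merges decarboxylation and ketone formation at nickel, so no alkyl iodide, thiohydroxamate or organozinc is needed. It sets out from 8, takes its acyl partner from half-ester 5, and comes back at 12. Half-ester 5 would be converted with 2,2'-dipyridyl disulfide and PPh3 into methyl (3R)-3-hydroxy-5-oxo-3-(prop-2-en-1-yl)-5-(pyridin-2-ylsulfanyl)pentanoate F7. Silylation (TESOTf, 2,6-lutidine) would give methyl (3R)-5-oxo-3-(prop-2-en-1-yl)-5-(pyridin-2-ylsulfanyl)-3-[(triethylsilyl)oxy]pentanoate F8. Linoleic acid 8 would be esterified with N-hydroxyphthalimide (N,N'-diisopropylcarbodiimide, DMAP) to give 1,3-dioxo-1,3-dihydro-2H-isoindol-2-yl (9Z,12Z)-octadeca-9,12-dienoate F9. Nickel-catalysed reductive decarboxylative acylation of F9 with F8 (NiBr2(dme), 4,4'-di-tert-butyl-2,2'-bipyridine, Zn dust, THF/DMA, rt) would give ketone 12.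

## Further compounds

F1 | step 10 | (3S)-3-({2-[(8Z,11Z)-heptadeca-8,11-dien-1-yl]-1,3-dioxolan-2-yl}methyl)-N-methoxy-N-methyl-3-[(triethylsilyl)oxy]hex-5-enamide | CCCCC/C=C\C/C=C\CCCCCCCC1(OCCO1)C[C@@](CC(=O)N(C)OC)(O[Si](CC)(CC)CC)CC=C
F2 | step 10 | (5R)-5-({2-[(8Z,11Z)-heptadeca-8,11-dien-1-yl]-1,3-dioxolan-2-yl}methyl)-5-[(triethylsilyl)oxy]octa-1,7-dien-3-one | CCCCC/C=C\C/C=C\CCCCCCCC1(OCCO1)C[C@@](CC(=O)C=C)(O[Si](CC)(CC)CC)CC=C
F3 | step 2 | dimethyl 3-(prop-2-en-1-yl)-3-[(triethylsilyl)oxy]pentanedioate | COC(=O)CC(CC=C)(O[Si](CC)(CC)CC)CC(=O)OC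
F4 | step 2 | 3-(prop-2-en-1-yl)-3-[(triethylsilyl)oxy]pentanedioic acid | OC(=O)CC(CC=C)(O[Si](CC)(CC)CC)CC(=O)O
F5 | step 2 | 4-(prop-2-en-1-yl)-4-[(triethylsilyl)oxy]oxane-2,6-dione | O=C1CC(CC=C)(O[Si](CC)(CC)CC)CC(=O)O1
F6 | step 2 | (3S)-5-methoxy-5-oxo-3-(prop-2-en-1-yl)-3-[(triethylsilyl)oxy]pentanoic acid | OC(=O)C[C@@](CC(=O)OC)(O[Si](CC)(CC)CC)CC=C
F7 | step 5 | methyl (3R)-3-hydroxy-5-oxo-3-(prop-2-en-1-yl)-5-(pyridin-2-ylsulfanyl)pentanoate | O=C(Sc1ccccn1)C[C@@](CC(=O)OC)(O)CC=C
F8 | step 5 | methyl (3R)-5-oxo-3-(prop-2-en-1-yl)-5-(pyridin-2-ylsulfanyl)-3-[(triethylsilyl)oxy]pentanoate | O=C(Sc1ccccn1)C[C@@](CC(=O)OC)(O[Si](CC)(CC)CC)CC=C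
F9 | step 5 | 1,3-dioxo-1,3-dihydro-2H-isoindol-2-yl (9Z,12Z)-octadeca-9,12-dienoate | CCCCC/C=C\C/C=C\CCCCCCCC(=O)ON1C(=O)c2ccccc2C1=O
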